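**Retrosynthetic overview**

1. The side chain is numbered C1' (ketone) to C12' with the carboxyl on C8'; ring A is the 3-acyl-4-hydroxy-6-methyl-5,6-dihydropyran-2-one. The strategy rests on C4', a methyl-bearing stereocentre two carbons from the E-C6'=C7' alkene. With C3' as a carboxyl this is an α-methyl γ,δ-unsaturated acid, opened by an Ireland–Claisen rearrangement (C4'–C5' bond) of the propionate of the (S)-C7' bis-allylic carbinol.
2. After the key step: the C3' acid becomes CH2I, C2'–C3' is made by alkylating the dianion of acetic acid, C1'–C3 (ring A) by O-acylation and O→C acyl shift on the preformed pyranone, and the tert-butyl ester is cleaved last.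
3. Before the key step: C8'=C9' comes from a Z-selective bromo-Wittig reaction on (S)-2-methylbutanal, C7'–C8' from a Suzuki coupling, and the C7' carbinol from Sharpless epoxidation of the dienol followed by reductive epoxide opening.
4. Rings: only ring A is formed, by lactonisation in step 14 on a side branch from methyl (R)-3-hydroxybutanoate; the main chain stays acyclic.

Key step: step 9

Remark on the chemistry: the tricarbonyl unit is drawn throughout as its 4-hydroxy enol tautomer.

**Route**

Step 1
Reactants: 1 (S)-2-methylbutan-1-ol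
Product: 2 (S)-2-methylbutanal
Conditions: TEMPO (cat.), KBr (cat.), aq. NaOCl, NaHCO3, CH2Cl2/H2O, 0 °C; dried CH2Cl2 solution used directly
Reagents that add atoms: none
Why: TEMPO-catalysed hypochlorite oxidation (Anelli oxidation) stops at the aldehyde and runs cold at buffered pH, so the α-stereocentre taken from the chiral pool should not enolise.

Step 2
Reactants: 3 tert-butyl 2-(triphenyl-λ5-phosphanylidene)acetate
Product: 5 tert-butyl 2-bromo-2-(triphenyl-λ5-phosphanylidene)acetate, via bromophosphonium succinimidate 4 (not isolated)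
Conditions: N-bromosuccinimide (1.0 equiv), CH2Cl2, −20 °C → 0 °C; water wash
Reagents that add atoms: N-bromosuccinimide, O=C1CCC(=O)N1Br
Why: Electrophilic bromination of a stabilised phosphorus ylide: the ylide carbon takes bromine from the reagent and the succinimide anion removes the remaining α-proton of the phosphonium ion, regenerating an ylide.

Step 3
Reactants: 2 (S)-2-methylbutanal; 5 tert-butyl 2-bromo-2-(triphenyl-λ5-phosphanylidene)acetate
Product: 6 tert-butyl (2Z,4S)-2-bromo-4-methylhex-2-enoate
Conditions: CH2Cl2, 0 °C → 40 °C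
Reagents that add atoms: none
Why: Wittig olefination with a stabilised α-bromo ylide should place the ester trans to the alkyl residue, which is the Z-bromoalkene, and the base-free conditions should leave the α-stereocentre of the aldehyde untouched.

Step 4
Reactants: 6 tert-butyl (2Z,4S)-2-bromo-4-methylhex-2-enoate; 7 (2E)-3-(4,4,5,5-tetramethyl-1,3,2-dioxaborolan-2-yl)prop-2-en-1-ol
Product: 8 tert-butyl (2E,4S)-2-[(1E)-3-hydroxyprop-1-en-1-yl]-4-methylhex-2-enoate
Conditions: Pd(PPh3)4 (5 mol %), K3PO4, THF/H2O, 60 °C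
Reagents that add atoms: none
Why: Suzuki–Miyaura coupling of the activated alkenyl bromide with the E-alkenylboronate proceeds with retention at both partners, so the sec-butyl group ends up cis to the new alkenyl branch (C7') and trans to the ester.

Step 5
Reactants: 8 tert-butyl (2E,4S)-2-[(1E)-3-hydroxyprop-1-en-1-yl]-4-methylhex-2-enoate
Product: 9 tert-butyl (2E,4S)-2-[(2R,3R)-3-(hydroxymethyl)oxiran-2-yl]-4-methylhex-2-enoate
Conditions: Ti(OiPr)4 (10 mol %), D-(−)-diisopropyl tartrate (12 mol %), tBuOOH, 4 Å molecular sieves, CH2Cl2, −20 °C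
Reagents that add atoms: tert-butyl hydroperoxide, CC(C)(C)OO
Why: Katsuki–Sharpless asymmetric epoxidation of the E-allylic alcohol: the D-(−)-tartrate catalyst sets both epoxide centres by reagent control (the enantiomeric series to the 2S,3S epoxides that the L-(+)-ester gives from E-allylic alcohols), independent of the remote C10' centre, and the electron-poor acrylate alkene is not epoxidised.

Step 6
Reactants: 9 tert-butyl (2E,4S)-2-[(2R,3R)-3-(hydroxymethyl)oxiran-2-yl]-4-methylhex-2-enoate
Product: 10 tert-butyl (2E,4S)-2-[(2R,3S)-3-(iodomethyl)oxiran-2-yl]-4-methylhex-2-enoate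
Conditions: I2, PPh3, imidazole, CH2Cl2, 0 °C
Reagents that add atoms: iodine, II
Why: Appel-type iodination (Garegg–Samuelsson conditions) replaces the primary hydroxyl by SN2 on the alkoxyphosphonium ion while imidazole buffers the acid, so the epoxide and its stereocentres are not touched (the descriptor at the CH2I-bearing carbon changes only through the priority rules).

Step 7
Reactants: 10 tert-butyl (2E,4S)-2-[(2R,3S)-3-(iodomethyl)oxiran-2-yl]-4-methylhex-2-enoate
Product: 11 tert-butyl (2E,4S)-2-[(1S)-1-hydroxyprop-2-en-1-yl]-4-methylhex-2-enoate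
Conditions: activated Zn dust, EtOH, 60 °C; aq. NH4Cl work-up
Reagents that add atoms: none
Why: Zinc-mediated reductive opening of a 2,3-epoxy iodide (β-elimination of the organozinc) breaks the C6'–O bond and forms the terminal alkene, so the C7'–O bond and its configuration from step 5 are kept and appear as the (S)-carbinol.

Step 8
Reactants: 11 tert-butyl (2E,4S)-2-[(1S)-1-hydroxyprop-2-en-1-yl]-4-methylhex-2-enoate; 12 propanoyl chloride
Product: 13 tert-butyl (2E,4S)-4-methyl-2-[(1S)-1-(propanoyloxy)prop-2-en-1-yl]hex-2-enoate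
Conditions: pyridine, CH2Cl2, 0 °C → rt
Reagents that add atoms: none
Why: O-acylation of the secondary alcohol by nucleophilic acyl substitution; no strongly nucleophilic amine is present that could trigger SN2' transposition of the Baylis–Hillman-type ester, and the carbinol centre is not involved.

Step 9
Reactants: 13 tert-butyl (2E,4S)-4-methyl-2-[(1S)-1-(propanoyloxy)prop-2-en-1-yl]hex-2-enoate
Product: 16 (2S,4E,6E,8S)-6-(tert-butoxycarbonyl)-2,8-dimethyldeca-4,6-dienoic acid, via silyl ketene acetal 14 (not isolated), via trimethylsilyl ester 15 (not isolated)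
Conditions: LiN(iPr)2 (1.2 equiv) premixed with Me3SiCl (3 equiv), THF, −78 °C, then 13; −78 °C → rt → 45 °C; 1 M HCl work-up
Reagents that add atoms: none
Why: Ireland–Claisen rearrangement: LiN(iPr)2 in THF without a dipolar additive removes the propionate α-proton through a closed six-membered transition state to give the E(O)-enolate, which Me3SiCl traps in situ as the E-silyl ketene acetal 14 (methyl cis to the allylic oxygen), and on warming 14 undergoes a concerted suprafacial [3,3]-sigmatropic shift through its vinyl group that forms the C4'–C5' bond and the silyl ester 15, hydrolysed to 16 on work-up. The closest known reaction type is the ester-enolate Claisen rearrangement of propionates of secondary allylic alcohols with 1,4-chirality transfer, which is also known for esters of Baylis–Hillman-type carbinols; no ring is closed. The one new stereocentre, C4', is controlled jointly by the (S)-C7' carbinol and the ketene acetal geometry: in the chair transition state the bulky 1-(tert-butoxycarbonyl)alkenyl substituent on C7' is equatorial, so the new C6'=C7' alkene is E and C5' meets the face of the ketene acetal that, with the methyl group axial, gives 2S in 16 (4'R in the target). The step needs site selectivity between the two allyl systems of the bis-allylic ester, and the substrate secures it because C5' is an unsubstituted terminus whereas a shift onto C9' would bond to the carbon bearing the sec-butyl group and force that group, which is cis to C7', into an axial position of the chair. It also needs a clean enolate geometry and chemoselective deprotonation, which the HMPA-free conditions and the in situ silylation should provide, the tert-butyl enoate being shielded by its α,β-substitution and its C10'–H being held in the alkene plane by allylic 1,3-strain.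

Step 10
Reactants: 16 (2S,4E,6E,8S)-6-(tert-butoxycarbonyl)-2,8-dimethyldeca-4,6-dienoic acid
Product: 18 tert-butyl (2E,4S)-2-[(1E,4S)-5-hydroxy-4-methylpent-1-en-1-yl]-4-methylhex-2-enoate, via mixed carbonic anhydride 17 (not isolated)
Conditions: iBuOCOCl, N-methylmorpholine, THF, −15 °C; then NaBH4, H2O, 0 °C
Reagents that add atoms: none
Why: Chemoselective reduction of a carboxylic acid through its mixed carbonic anhydride with NaBH4, which should leave the tert-butyl ester and the diene alone, and cold activation with a weak base should not epimerise C4'.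

Step 11
Reactants: 18 tert-butyl (2E,4S)-2-[(1E,4S)-5-hydroxy-4-methylpent-1-en-1-yl]-4-methylhex-2-enoate
Product: 19 tert-butyl (2E,4S)-2-[(1E,4S)-5-iodo-4-methylpent-1-en-1-yl]-4-methylhex-2-enoate
Conditions: I2, PPh3, imidazole, CH2Cl2, 0 °C → rt
Reagents that add atoms: iodine, II
Why: Appel-type iodination by SN2 at the primary carbinol carbon; the adjacent C4' centre is not involved.

Step 12
Reactants: 19 tert-butyl (2E,4S)-2-[(1E,4S)-5-iodo-4-methylpent-1-en-1-yl]-4-methylhex-2-enoate; 20 acetic acid
Product: 21 (4R,6E,8E,10S)-8-(tert-butoxycarbonyl)-4,10-dimethyldodeca-6,8-dienoic acid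
Conditions: 20 (3 equiv), LiN(iPr)2 (6 equiv), THF/DMPU, 0 °C; then 19, 0 °C → 40 °C; aq. HCl to pH 3
Reagents that add atoms: none
Why: Alkylation of a carboxylic acid dianion (dilithium acetate) by SN2 at the primary iodide adds C1' and C2' in one operation, and the hindered tert-butyl ester should resist the nucleophile (C4' is unchanged; its descriptor becomes R only through the priority rules).

Step 13
Reactants: 22 methyl (3R)-3-hydroxybutanoate; 23 tert-butyl acetate
Product: 24 tert-butyl (5R)-5-hydroxy-3-oxohexanoate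
Conditions: 23 (3.3 equiv), LiN(iPr)2 (3.3 equiv), THF, −78 °C; then 22, −78 → −20 °C; aq. NH4Cl
Reagents that add atoms: none
Why: Crossed Claisen condensation of excess lithio tert-butyl acetate with the methyl ester; the hydroxyl is carried as its alkoxide and the product as its enolate, so the carbinol stereocentre is not affected.

Step 14
Reactants: 24 tert-butyl (5R)-5-hydroxy-3-oxohexanoate
Product: 25 (6R)-4-hydroxy-6-methyl-5,6-dihydro-2H-pyran-2-one
Conditions: CF3CO2H, CH2Cl2, rt
Reagents that add atoms: none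
Why: Acid-mediated tert-butyl ester cleavage and lactonisation of the δ-hydroxy β-keto acid close ring A as the six-membered dihydropyran-2,4-dione (enol form) without touching C6.

Step 15
Reactants: 21 (4R,6E,8E,10S)-8-(tert-butoxycarbonyl)-4,10-dimethyldodeca-6,8-dienoic acid; 25 (6R)-4-hydroxy-6-methyl-5,6-dihydro-2H-pyran-2-one
Product: 27 tert-butyl (2E,4S)-2-[(1E,4R)-7-[(6R)-4-hydroxy-6-methyl-2-oxo-5,6-dihydro-2H-pyran-3-yl]-4-methyl-7-oxohept-1-en-1-yl]-4-methylhex-2-enoate, via enol ester 26 (not isolated)
Conditions: DCC (1.1 equiv), DMAP (1.2 equiv), CH2Cl2, 0 °C → rt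
Reagents that add atoms: none
Why: Carbodiimide O-acylation of the enol followed by DMAP-mediated O→C acyl migration (Fries-type 1,3-acyl shift through the acylpyridinium–enolate pair) to C3 gives the chelated 3-acyl-4-hydroxy form, the standard way to acylate 4-hydroxy-5,6-dihydropyran-2-ones at C3.

Step 16
Reactants: 27 tert-butyl (2E,4S)-2-[(1E,4R)-7-[(6R)-4-hydroxy-6-methyl-2-oxo-5,6-dihydro-2H-pyran-3-yl]-4-methyl-7-oxohept-1-en-1-yl]-4-methylhex-2-enoate
Product: 28 (2E,4S)-2-[(1E,4R)-7-[(6R)-4-hydroxy-6-methyl-2-oxo-5,6-dihydro-2H-pyran-3-yl]-4-methyl-7-oxohept-1-en-1-yl]-4-methylhex-2-enoic acid (CNP0281879.1)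
Conditions: CF3CO2H/CH2Cl2 (1:4), 0 °C → rt
Reagents that add atoms: none
Why: Acidolysis of the tert-butyl ester with loss of isobutene; the acylpyranone (itself formed in this acid) and the electron-poor dienoic acid should be stable, and no stereocentre is involved.

**Compound list**

1 | (S)-2-methylbutan-1-ol | CC[C@H](C)CO | starting material
2 | (S)-2-methylbutanal | CC[C@H](C)C=O | intermediate
3 | tert-butyl 2-(triphenyl-λ5-phosphanylidene)acetate | CC(C)(C)OC(=O)C=P(c1ccccc1)(c1ccccc1)c1ccccc1 | starting material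
4 | (1-bromo-2-tert-butoxy-2-oxoethyl)triphenylphosphonium succinimidate | CC(C)(C)OC(=O)C(Br)[P+](c1ccccc1)(c1ccccc1)c1ccccc1.O=C1CCC(=O)[N-]1 | intermediate
5 | tert-butyl 2-bromo-2-(triphenyl-λ5-phosphanylidene)acetate | CC(C)(C)OC(=O)C(Br)=P(c1ccccc1)(c1ccccc1)c1ccccc1 | intermediate
6 | tert-butyl (2Z,4S)-2-bromo-4-methylhex-2-enoate | CC[C@H](C)/C=C(\Br)C(=O)OC(C)(C)C | intermediate
7 | (2E)-3-(4,4,5,5-tetramethyl-1,3,2-dioxaborolan-2-yl)prop-2-en-1-ol | OC/C=C/B1OC(C)(C)C(C)(C)O1 | starting material
8 | tert-butyl (2E,4S)-2-[(1E)-3-hydroxyprop-1-en-1-yl]-4-methylhex-2-enoate | CC[C@H](C)/C=C(\C=C\CO)C(=O)OC(C)(C)C | intermediate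
9 | tert-butyl (2E,4S)-2-[(2R,3R)-3-(hydroxymethyl)oxiran-2-yl]-4-methylhex-2-enoate | CC[C@H](C)/C=C(\[C@H]1O[C@@H]1CO)C(=O)OC(C)(C)C | intermediate
10 | tert-butyl (2E,4S)-2-[(2R,3S)-3-(iodomethyl)oxiran-2-yl]-4-methylhex-2-enoate | CC[C@H](C)/C=C(\[C@H]1O[C@@H]1CI)C(=O)OC(C)(C)C | intermediate
11 | tert-butyl (2E,4S)-2-[(1S)-1-hydroxyprop-2-en-1-yl]-4-methylhex-2-enoate | CC[C@H](C)/C=C(\[C@H](C=C)O)C(=O)OC(C)(C)C | intermediate
12 | propanoyl chloride | CCC(=O)Cl | starting material
13 | tert-butyl (2E,4S)-4-methyl-2-[(1S)-1-(propanoyloxy)prop-2-en-1-yl]hex-2-enoate | CC[C@H](C)/C=C(\[C@H](C=C)OC(=O)CC)C(=O)OC(C)(C)C | intermediate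
14 | tert-butyl (2E,4S)-4-methyl-2-[(1S)-1-{[(1E)-1-(trimethylsilyloxy)prop-1-en-1-yl]oxy}prop-2-en-1-yl]hex-2-enoate | CC[C@H](C)/C=C(\[C@H](C=C)O/C(O[Si](C)(C)C)=C\C)C(=O)OC(C)(C)C | intermediate
15 | trimethylsilyl (2S,4E,6E,8S)-6-(tert-butoxycarbonyl)-2,8-dimethyldeca-4,6-dienoate | CC[C@H](C)/C=C(\C=C\C[C@H](C)C(=O)O[Si](C)(C)C)C(=O)OC(C)(C)C | intermediate
16 | (2S,4E,6E,8S)-6-(tert-butoxycarbonyl)-2,8-dimethyldeca-4,6-dienoic acid | CC[C@H](C)/C=C(\C=C\C[C@H](C)C(=O)O)C(=O)OC(C)(C)C | intermediate
17 | (2S,4E,6E,8S)-6-(tert-butoxycarbonyl)-2,8-dimethyldeca-4,6-dienoic 2-methylpropyl carbonic anhydride | CC[C@H](C)/C=C(\C=C\C[C@H](C)C(=O)OC(=O)OCC(C)C)C(=O)OC(C)(C)C | intermediate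
18 | tert-butyl (2E,4S)-2-[(1E,4S)-5-hydroxy-4-methylpent-1-en-1-yl]-4-methylhex-2-enoate | CC[C@H](C)/C=C(\C=C\C[C@H](C)CO)C(=O)OC(C)(C)C | intermediate
19 | tert-butyl (2E,4S)-2-[(1E,4S)-5-iodo-4-methylpent-1-en-1-yl]-4-methylhex-2-enoate | CC[C@H](C)/C=C(\C=C\C[C@H](C)CI)C(=O)OC(C)(C)C | intermediate
20 | acetic acid | CC(=O)O | starting material
21 | (4R,6E,8E,10S)-8-(tert-butoxycarbonyl)-4,10-dimethyldodeca-6,8-dienoic acid | CC[C@H](C)/C=C(\C=C\C[C@H](C)CCC(=O)O)C(=O)OC(C)(C)C | intermediate
22 | methyl (3R)-3-hydroxybutanoate | COC(=O)C[C@@H](C)O | starting material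
23 | tert-butyl acetate | CC(=O)OC(C)(C)C | starting material
24 | tert-butyl (5R)-5-hydroxy-3-oxohexanoate | C[C@@H](O)CC(=O)CC(=O)OC(C)(C)C | intermediate
25 | (6R)-4-hydroxy-6-methyl-5,6-dihydro-2H-pyran-2-one | C[C@@H]1CC(O)=CC(=O)O1 | intermediate
26 | (6R)-6-methyl-2-oxo-5,6-dihydro-2H-pyran-4-yl (4R,6E,8E,10S)-8-(tert-butoxycarbonyl)-4,10-dimethyldodeca-6,8-dienoate | CC[C@H](C)/C=C(\C=C\C[C@H](C)CCC(=O)OC1=CC(=O)O[C@H](C)C1)C(=O)OC(C)(C)C | intermediate
27 | tert-butyl (2E,4S)-2-[(1E,4R)-7-[(6R)-4-hydroxy-6-methyl-2-oxo-5,6-dihydro-2H-pyran-3-yl]-4-methyl-7-oxohept-1-en-1-yl]-4-methylhex-2-enoate | CC[C@H](C)/C=C(\C=C\C[C@H](C)CCC(=O)C1=C(O)C[C@@H](C)OC1=O)C(=O)OC(C)(C)C | intermediate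
28 | (2E,4S)-2-[(1E,4R)-7-[(6R)-4-hydroxy-6-methyl-2-oxo-5,6-dihydro-2H-pyran-3-yl]-4-methyl-7-oxohept-1-en-1-yl]-4-methylhex-2-enoic acid | CC[C@H](C)/C=C(\C=C\C[C@H](C)CCC(=O)C1=C(O)C[C@@H](C)OC1=O)C(=O)O | target

**Step count**

Total: 16 steps. Longest linear sequence: 13 steps (steps 1, 3 to 12, 15 and 16, from (S)-2-methylbutan-1-ol); step 2 and steps 13 and 14 are side branches.

**Steps most likely to fail, with fallbacks**

Step 9 (Ireland–Claisen rearrangement). Leakage to the Z(O)-enolate would lower the selectivity at C4' and give an epimer that differs only at a remote centre and would be hard to remove. The amide base could also attack the enoate, or part of the material could rearrange through the acrylate alkene. The fallback sets the C4' centre by an auxiliary instead of by chirality transfer; it sets out from dienol 8 and comes back at acid 16. Appel bromination of 8 (CBr4, PPh3, CH2Cl2, 0 °C) should give the allylic bromide tert-butyl (2E,4S)-2-[(1E)-3-bromoprop-1-en-1-yl]-4-methylhex-2-enoate F1. Evans alkylation of the sodium enolate of commercial (4R)-4-benzyl-3-propanoyl-1,3-oxazolidin-2-one (NaN(SiMe3)2, THF, −78 °C) with F1 forms the C4'–C5' bond on the enolate face away from the benzyl group and should give the imide (4R)-4-benzyl-3-[(2S,4E,6E,8S)-6-(tert-butoxycarbonyl)-2,8-dimethyldeca-4,6-dienoyl]-1,3-oxazolidin-2-one F2. Cleavage with LiOH/H2O2 (THF/H2O, 0 °C) then releases 16, the E-C6'=C7' geometry having been fixed in step 4.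

Step 12 (alkylation of dilithium acetate). The strongly basic, poorly soluble dianion may react sluggishly at the β-branched primary iodide or cause E2 elimination. The fallback uses a soft, weakly basic nucleophile; it sets out from iodide 19 and comes back at acid 21. Alkylation of sodium dimethyl malonate (NaH, DMF, 60 °C) with 19 should give dimethyl 2-[(2S,4E,6E,8S)-6-(tert-butoxycarbonyl)-2,8-dimethyldeca-4,6-dien-1-yl]propanedioate F3. Saponification of the two methyl esters only (LiOH, THF/H2O, rt) gives 2-[(2S,4E,6E,8S)-6-(tert-butoxycarbonyl)-2,8-dimethyldeca-4,6-dien-1-yl]propanedioic acid F4, and decarboxylation in pyridine at 100 °C gives 21.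

Step 5 (asymmetric epoxidation). The allylic alkene is conjugated to an electron-poor acrylate and may be epoxidised slowly, and the vinyl epoxide formed may be opened by the alkoxide or hydroperoxide at the titanium centre. The fallback makes the carbinol by C–C bond formation and resolution; it sets out from bromoenoate 6 and comes back at carbinol 11, bypassing steps 4 to 7. Nozaki–Hiyama–Kishi coupling of 6 with acrolein (CrCl2, catalytic NiCl2, DMF, rt), which should keep the alkene geometry through the σ-bonded alkenyl nickel and chromium species, gives the epimeric carbinol tert-butyl (2E,4S)-2-[(1RS)-1-hydroxyprop-2-en-1-yl]-4-methylhex-2-enoate F5. Lipase-catalysed acylation (Burkholderia cepacia lipase, vinyl acetate, tBuOMe, 35 °C) should acetylate the (1R)-epimer, as the empirical size rule for secondary alcohols predicts with vinyl as the medium and the enoate as the large group, and leave 11, separated by chromatography; at most half of the material can be used.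

**Further compounds**

F1 | step 9 | tert-butyl (2E,4S)-2-[(1E)-3-bromoprop-1-en-1-yl]-4-methylhex-2-enoate | CC[C@H](C)/C=C(\C=C\CBr)C(=O)OC(C)(C)C
F2 | step 9 | (4R)-4-benzyl-3-[(2S,4E,6E,8S)-6-(tert-butoxycarbonyl)-2,8-dimethyldeca-4,6-dienoyl]-1,3-oxazolidin-2-one | CC[C@H](C)/C=C(\C=C\C[C@H](C)C(=O)N1[C@H](Cc2ccccc2)COC1=O)C(=O)OC(C)(C)C
F3 | step 12 | dimethyl 2-[(2S,4E,6E,8S)-6-(tert-butoxycarbonyl)-2,8-dimethyldeca-4,6-dien-1-yl]propanedioate | CC[C@H](C)/C=C(\C=C\C[C@H](C)CC(C(=O)OC)C(=O)OC)C(=O)OC(C)(C)C
F4 | step 12 | 2-[(2S,4E,6E,8S)-6-(tert-butoxycarbonyl)-2,8-dimethyldeca-4,6-dien-1-yl]propanedioic acid | CC[C@H](C)/C=C(\C=C\C[C@H](C)CC(C(=O)O)C(=O)O)C(=O)OC(C)(C)C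
F5 | step 5 | tert-butyl (2E,4S)-2-[(1RS)-1-hydroxyprop-2-en-1-yl]-4-methylhex-2-enoate | CC[C@H](C)/C=C(\C(O)C=C)C(=O)OC(C)(C)C
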